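**Assumption:** lignan numbering is used (C7 = ring carbon bearing the aryl group, C8 = carbon bearing CH2OH, C8' = carbon bearing the benzyl group). The SMILES corresponds to the (2S,3R,4R)-tetrahydrofuran with 2,3-trans / 3,4-cis substituents.

## Retrosynthetic overview

1. Target 11 ⇐ dibenzyl ether 10 by removal of the two phenol protecting groups.
2. 10 ⇐ acyclic epoxy cinnamyl ether 9 by a Ti(III) epoxide-opening / 5-exo-trig radical cyclization. This forms C8–C8', the tetrahydrofuran ring, the CH2OH and the ArCH2 group in one step; the single C7 stereocenter controls C8 and C8'.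
3. 9 ⇐ epoxy tosylate 7 + allylic alcohol 4 by stereoinvertive benzylic epoxide opening (forms C7–O, sets C7), then re-closure to the terminal epoxide.
4. 7 ⇐ 4 by Sharpless asymmetric epoxidation, the only source of chirality; both halves of the lignan come from the same alcohol 4 ⇐ sinapic acid 1.
5. Ring order: aryl-oxirane (step 3), terminal oxirane (step 5), tetrahydrofuran (step 6, the only ring in the target besides the arenes).

## Route

**Step 1**
Reactants: 1, sinapic acid [(E)-3-(4-hydroxy-3,5-dimethoxyphenyl)prop-2-enoic acid]; 2, benzyl bromide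
Product: 3, benzyl (E)-3-[4-(benzyloxy)-3,5-dimethoxyphenyl]prop-2-enoate
Conditions: BnBr (2.5 equiv), K2CO3, DMF, 60 °C
Reagents that add atoms: benzyl bromide (2), BrCc1ccccc1
Why: Williamson O-alkylation of the phenoxide and carboxylate protects the phenol and activates the acid for reduction in one operation; no stereocenter is formed.

**Step 2**
Reactants: 3
Product: 4, (E)-3-[4-(benzyloxy)-3,5-dimethoxyphenyl]prop-2-en-1-ol (4-O-benzylsinapyl alcohol)
Conditions: DIBAL-H (2.5 equiv), CH2Cl2, −78 → 0 °C; Rochelle salt work-up
Reagents that add atoms: none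
Why: DIBAL 1,2-reduction of an enoate gives the (E)-allylic alcohol with the alkene untouched; the benzyl alcohol by-product is removed by chromatography.

**Step 3**
Reactants: 4
Product: 7, [(2S,3S)-3-[4-(benzyloxy)-3,5-dimethoxyphenyl]oxiran-2-yl]methyl 4-methylbenzenesulfonate
Conditions: Ti(OiPr)4 (10 mol%), L-(+)-DIPT (14 mol%), t-BuOOH, 4 Å MS, CH2Cl2, −20 °C; then P(OMe)3; then TsCl, Et3N, DMAP (cat.), −10 → 0 °C; recrystallise
Reagents that add atoms: tert-butyl hydroperoxide (5), CC(C)(C)OO (epoxide O); p-toluenesulfonyl chloride (6), Cc1ccc(cc1)S(Cl)(=O)=O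
Why: Katsuki–Sharpless asymmetric epoxidation of an (E)-allylic alcohol with L-(+)-tartrate gives the (2S,3S)-epoxide, and in situ tosylation traps the sensitive aryl glycidol as a crystalline sulfonate that allows ee upgrade.

**Step 4**
Reactants: 7; 4 (1.5 equiv)
Product: 8, (2S,3R)-3-[4-(benzyloxy)-3,5-dimethoxyphenyl]-3-{[(2E)-3-[4-(benzyloxy)-3,5-dimethoxyphenyl]prop-2-en-1-yl]oxy}-2-hydroxypropyl 4-methylbenzenesulfonate
Conditions: BF3·OEt2 (10 mol%), CH2Cl2, −40 → −20 °C; Et3N quench
Reagents that add atoms: none beyond 4, which is incorporated whole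
Why: Lewis-acid-catalysed alcoholysis of an aryl glycidyl sulfonate occurs at the benzylic carbon with inversion (SN2-like, because the twisted 4-alkoxy group and the CH2OTs group disfavour a free cation), so the (3S)-epoxide carbon becomes the (R)-ether carbon, which has the target's C7 geometry.

**Step 5**
Reactants: 8
Product: 9, (2S)-2-[(R)-[4-(benzyloxy)-3,5-dimethoxyphenyl]{[(2E)-3-[4-(benzyloxy)-3,5-dimethoxyphenyl]prop-2-en-1-yl]oxy}methyl]oxirane
Conditions: K2CO3, MeOH/THF, 0 °C → rt
Reagents that add atoms: none
Why: intramolecular Williamson (3-exo-tet) displacement of the primary tosylate by the C8 alkoxide gives the terminal epoxide; C8 is retained and C7 is not involved.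

**Step 6**
Reactants: 9
Product: 10, [(2S,3R,4R)-2-[4-(benzyloxy)-3,5-dimethoxyphenyl]-4-{[4-(benzyloxy)-3,5-dimethoxyphenyl]methyl}oxolan-3-yl]methanol
Conditions: Cp2TiCl (from Cp2TiCl2 2.5 equiv, Zn dust), THF, rt, added slowly to dilute 9; then aq NaH2PO4
Reagents that add atoms: none (two H from work-up)
Why: Nugent–RajanBabu Ti(III) epoxide opening gives the C8 radical (C9–OTi), which undergoes 5-exo-trig cyclization onto the cinnamyl ether through a Beckwith–Houk chair transition state with the C7 aryl pseudo-equatorial, placing the aryl trans to CH2O[Ti] and CH2O[Ti] cis to the new benzyl group; the benzylic radical is then reduced by a second Ti(III) and protonated. The C8 configuration of 9 is erased at the radical stage, so only C7 matters; a moderate dr with the 2,3-trans/3,4-cis isomer major is expected, and minor isomers are removed by chromatography.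

**Step 7**
Reactants: 10
Product: 11, (+)-(7S,8R,8'R)-5,5'-dimethoxylariciresinol = 4-[(2S,3R,4R)-4-[(4-hydroxy-3,5-dimethoxyphenyl)methyl]-3-(hydroxymethyl)oxolan-2-yl]-2,6-dimethoxyphenol
Conditions: H2 (1 atm), 10% Pd/C, EtOAc, rt, stopped at full debenzylation
Reagents that add atoms: none
Why: hydrogenolysis of aryl benzyl ethers is much faster under neutral conditions than cleavage of the dialkyl benzylic C7–O bond, and no stereocenter is touched.

**Note on descriptors:** C7 is (R) in 8 and 9 and (S) in 10 and 11 with unchanged geometry. The label changes only because C8 outranks the aryl group while it carries oxygen.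

## Compound list

1 | sinapic acid | COc1cc(/C=C/C(=O)O)cc(OC)c1O | starting material
2 | benzyl bromide | BrCc1ccccc1 | starting material (reagent)
3 | benzyl (E)-3-[4-(benzyloxy)-3,5-dimethoxyphenyl]prop-2-enoate | COc1cc(/C=C/C(=O)OCc2ccccc2)cc(OC)c1OCc1ccccc1 | intermediate
4 | (E)-3-[4-(benzyloxy)-3,5-dimethoxyphenyl]prop-2-en-1-ol | COc1cc(/C=C/CO)cc(OC)c1OCc1ccccc1 | intermediate (used in steps 3 and 4)
5 | tert-butyl hydroperoxide | CC(C)(C)OO | starting material (reagent)
6 | p-toluenesulfonyl chloride | Cc1ccc(cc1)S(Cl)(=O)=O | starting material (reagent)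
7 | (2S,3S)-epoxy tosylate | Cc1ccc(cc1)S(=O)(=O)OC[C@@H]1O[C@H]1c1cc(OC)c(OCc2ccccc2)c(OC)c1 | intermediate
8 | (2S,3R)-hydroxy tosylate cinnamyl ether | COc1cc(/C=C/CO[C@H](c2cc(OC)c(OCc3ccccc3)c(OC)c2)[C@@H](O)COS(=O)(=O)c2ccc(C)cc2)cc(OC)c1OCc1ccccc1 | intermediate
9 | (S)-oxirane / (R)-benzylic cinnamyl ether | COc1cc(/C=C/CO[C@H](c2cc(OC)c(OCc3ccccc3)c(OC)c2)[C@@H]2CO2)cc(OC)c1OCc1ccccc1 | intermediate
10 | 4,4'-di-O-benzyl-5,5'-dimethoxylariciresinol (2S,3R,4R) | COc1cc(C[C@H]2CO[C@H](c3cc(OC)c(OCc4ccccc4)c(OC)c3)[C@H]2CO)cc(OC)c1OCc1ccccc1 | intermediate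
11 | (+)-(7S,8R,8'R)-5,5'-dimethoxylariciresinol | COc1cc(C[C@H]2CO[C@H](c3cc(OC)c(O)c(OC)c3)[C@H]2CO)cc(OC)c1O | target

## Summary

Total steps: 7. Longest linear sequence: 7 (sinapic acid → 11; alcohol 4 is used twice, so there is no separate branch).

Three steps most likely to fail, each with a fallback:

1. **Step 6 (radical cascade).** Risks are insufficient diastereoselectivity at C8/C8' and over-reduction of the C8 radical before cyclization. Fallback: use the aryl propargyl alcohol (3-arylprop-2-yn-1-ol) in step 4, so that a 5-exo-dig cyclization only has to relay C7 → C8 (trans) and gives a 4-benzylidene tetrahydrofuran. C8' is then set by heterogeneous hydrogenation from the face opposite the C3 substituent (3,4-cis), concurrent with debenzylation.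
2. **Step 4 (epoxide opening).** Risks are BF3-induced ionisation of the cinnamyl alcohol 4 and partial SN1 leakage that erodes C7. Fallback: open the free (2S,3S)-epoxy alcohol with allyl alcohol in excess under Ti(OiPr)4 mediation (chelate-delivered, C3-selective, inversion) and convert the diol to the terminal epoxide. The aryl group is then attached to the allyl ether by cross-metathesis with 4-benzyloxy-3,5-dimethoxystyrene to reach 9.
3. **Step 7 (debenzylation).** The risk is competing hydrogenolysis of the benzylic C7–O ring bond, giving the seco-lignan. Fallback: redesign the protecting-group strategy around fluoride-labile TIPS ethers (syringaldehyde → TIPS ether → HWE → DIBAL, then the same sequence, with a non-methanolic base in step 5) and finish with TBAF instead of hydrogenation.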